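**Assumption:** gibberellic acid (GA3), the bulk fermentation product sold as a plant-growth regulator, is taken as the commercially available chiral starting material; N,N-dimethylformamide dimethyl acetal supplies C-20.

**Numbering and abbreviations:** gibberellane numbering (ring A = C-1 to C-5 plus C-10); α is the face of C-4 that carries C-19, β the face of the 3-OH. GA28 stands for the target gibberellin, 3β,13-dihydroxygibberell-16-ene-7,19,20-trioic acid. The route is a paper design and has not been run.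

## Retrosynthetic overview

1. GA28 (12) ⇐ ring-A-saturated C-20 dimethylamide 9: thiolate cleaves the esters, then the neighbouring C-19 acid expels the amine through the 19,20-anhydride.
2. 9 ⇐ Δ1-amide 8 (amide-directed hydrogenation); 8 ⇐ 2α-allylic alcohol 5 + DMF dimethyl acetal 6. The bond from C-10 to C-20 forms by a [2,3]-sigmatropic shift (Büchi rearrangement) that transfers chirality from O-2α to C-10α.
3. 5 ⇐ iso-lactone 2 (silylation, saponification) ⇐ GA3 (1) by allylic transposition of the lactone from C-10 to C-2.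
4. Rings: carbocycles A, B, C and D and every stereocentre except C-10 come intact from GA3. Only the lactone ring is moved (step 1) and opened (step 3), and a transient anhydride ring appears in step 7. C-10 is re-set from C-2, which is itself set by C-4.

## Route

**Step 1**
Reactants: 1 gibberellic acid (GA3)
Product: 2 iso-gibberellic acid (19,2α-lactone with a 1(10)-alkene)
Conditions: 0.05 M aq. NaOH (2 equiv), 20 °C, ca. 2 h (HPLC control); then 1 M HCl to pH 3, 0 °C
Reagents that add atoms: none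
Why: in weak alkali the allylic γ-lactone of GA3 undergoes its known SN2′-type allylic lactone transposition from C-10 to C-2 (assisted by the ionised 3β-hydroxyl, hence done before silylation), and because the C-19 carboxylate is tethered to the α-face of C-4 the new bond from C-2 to oxygen can only form on the α-face, which sets C-2 and moves the alkene to the 1(10) position.

**Step 2**
Reactants: 2 iso-gibberellic acid
Product: 4 3β,13-bis-O-TBS iso-gibberellic acid, via silyl ester 3 (not isolated)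
Conditions: TBSOTf (3.5 equiv), 2,6-lutidine (6 equiv), CH2Cl2, −20 → 20 °C; then THF/H2O/AcOH 8:1:1, 20 °C, 30 min
Reagents that add atoms: tert-butyldimethylsilyl trifluoromethanesulfonate (TBSOTf), CC(C)(C)[Si](C)(C)OS(=O)(=O)C(F)(F)F
Why: O-silylation with a silyl triflate caps the hindered secondary 3β-OH and the tertiary bridgehead 13-OH, the labile silyl ester is hydrolysed in the aqueous acetic acid stage, and no stereocentre is touched.

**Step 3**
Reactants: 4 3β,13-bis-O-TBS iso-gibberellic acid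
Product: 5 2α-hydroxy-3β,13-bis(TBS-oxy)-20-norgibberella-1(10),16-diene-7,19-dioic acid
Conditions: KOH (6 equiv), THF/MeOH/H2O 2:2:1, 50 °C, 6 h; then 0.5 M HCl to pH 4, 0 °C, EtOAc; used at once
Reagents that add atoms: potassium hydroxide, [K+].[OH-]
Why: saponification by acyl–oxygen cleavage opens the bridged γ-lactone irreversibly as the dicarboxylate and frees the allylic 2α-OH with retention, while the silylated 3-oxygen cannot undergo retro-aldol cleavage and hindered silyl ethers survive hydroxide.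

**Step 4**
Reactants: 5 the 2α-hydroxy diacid; 6 N,N-dimethylformamide dimethyl acetal
Product: 8 7,19-dimethyl ester 20-(N,N-dimethylamide) of 3β,13-bis(TBS-oxy)gibberella-1,16-diene-7,19,20-trioic acid, via amide acetal 7 (not isolated)
Conditions: HC(OMe)2NMe2 (10 equiv), toluene, 60 °C, 2 h; then xylene, 140 °C, 16 h, MeOH distilled off
Reagents that add atoms: N,N-dimethylformamide dimethyl acetal (6), COC(OC)N(C)C
Why: the amide acetal methylates both carboxylic acids and exchanges onto the 2α-OH (masking it before C-19 becomes an ester, so it cannot relactonise), then loses methanol to an allyloxy(dimethylamino)carbene that undergoes the Büchi [2,3]-sigmatropic rearrangement, forming the bond from C-10 to C-20 suprafacially on the α-face from which the oxygen at C-2 departs and moving the alkene to the 1,2-position, so the quaternary C-10 configuration is dictated by C-2.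

**Step 5**
Reactants: 8 the Δ1 C-20 amide
Product: 9 7,19-dimethyl ester 20-(N,N-dimethylamide) of 3β,13-bis(TBS-oxy)gibberell-16-ene-7,19,20-trioic acid
Conditions: H2 (1 atm), [Ir(cod)(PCy3)(py)]PF6 (5 mol %), CH2Cl2, 0 °C, stopped after 1 equiv H2
Reagents that add atoms: none
Why: in this carbonyl-directed homogeneous hydrogenation the C-20 amide oxygen binds the cationic iridium and delivers hydrogen to the adjacent 1,2-alkene from the α-face (away from the 3β-silyloxy group), whereas the 16-ene has only a shielding, non-coordinating tertiary silyl ether nearby; no stereocentre is created.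

**Step 6**
Reactants: 9 the ring-A-saturated amide diester
Product: 10 20-(N,N-dimethylamide) of 3β,13-bis(TBS-oxy)gibberell-16-ene-7,19,20-trioic acid (free 7- and 19-acids)
Conditions: NaSEt (6 equiv), DMF, 80 °C, 4 h; then 0.5 M HCl to pH 3, 0 °C
Reagents that add atoms: none
Why: thiolate cleaves both methyl esters by SN2 attack at the O-methyl carbon, which is indifferent to the steric shielding of the axial C-19 carboxyl and is too weakly basic to epimerise C-6, while amide, silyl ethers and alkene are inert.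

**Step 7**
Reactants: 10 the bis-silyl diacid amide
Product: 12 GA28, via cyclic anhydride 11 (not isolated)
Conditions: 48% aq. HF/MeCN 1:9, 25–40 °C, 12 h; concentrate; then 0.2 M aq. LiOH/THF, 0 °C, 20 min; HCl to pH 3; reversed-phase chromatography
Reagents that add atoms: lithium hydroxide (aqueous), [Li+].[OH-]
Why: aqueous HF removes both silyl ethers and at low pH the C-19 acid, held 1,3-diaxial to the C-20 amide, attacks it in a neighbouring-group acyl transfer (as in maleamic and Kemp-type amide acids) to give the 19,20-anhydride with loss of dimethylamine, which cold hydroxide opens to the tricarboxylic acid without touching a stereocentre.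

## Compound list

1 | gibberellic acid (GA3): 3β,13-dihydroxy-20-norgibberella-1,16-diene-7,19-dioic acid 19,10α-lactone | C=C1C[C@]23C[C@@]1(O)CC[C@H]2[C@]14C=C[C@H](O)[C@@](C)(C(=O)O4)[C@H]1[C@@H]3C(=O)O | starting material
2 | iso-gibberellic acid: 3β,13-dihydroxy-20-norgibberella-1(10),16-diene-7,19-dioic acid 19,2α-lactone | C=C1C[C@]23C[C@@]1(O)CC[C@H]2C1=C[C@@H]4[C@H](O)[C@@](C)(C(=O)O4)[C@H]1[C@@H]3C(=O)O | intermediate
3 | tert-butyldimethylsilyl ester of 3β,13-bis-O-TBS iso-gibberellic acid (not isolated) | C=C1C[C@]23C[C@@]1(O[Si](C)(C)C(C)(C)C)CC[C@H]2C1=C[C@@H]4[C@H](O[Si](C)(C)C(C)(C)C)[C@@](C)(C(=O)O4)[C@H]1[C@@H]3C(=O)O[Si](C)(C)C(C)(C)C | intermediate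
4 | 3β,13-bis-O-TBS iso-gibberellic acid (19,2α-lactone, free 7-acid) | C=C1C[C@]23C[C@@]1(O[Si](C)(C)C(C)(C)C)CC[C@H]2C1=C[C@@H]4[C@H](O[Si](C)(C)C(C)(C)C)[C@@](C)(C(=O)O4)[C@H]1[C@@H]3C(=O)O | intermediate
5 | 2α-hydroxy-3β,13-bis(TBS-oxy)-20-norgibberella-1(10),16-diene-7,19-dioic acid | C=C1C[C@]23C[C@@]1(O[Si](C)(C)C(C)(C)C)CC[C@H]2C1=C[C@@H](O)[C@H](O[Si](C)(C)C(C)(C)C)[C@@](C)(C(=O)O)[C@H]1[C@@H]3C(=O)O | intermediate
6 | N,N-dimethylformamide dimethyl acetal | COC(OC)N(C)C | starting material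
7 | dimethyl 2α-[(dimethylamino)(methoxy)methoxy]-3β,13-bis(TBS-oxy)-20-norgibberella-1(10),16-diene-7,19-dioate (epimers at the acetal carbon; not isolated) | C=C1C[C@]23C[C@@]1(O[Si](C)(C)C(C)(C)C)CC[C@H]2C1=C[C@@H](OC(OC)N(C)C)[C@H](O[Si](C)(C)C(C)(C)C)[C@@](C)(C(=O)OC)[C@H]1[C@@H]3C(=O)OC | intermediate
8 | 7,19-dimethyl ester 20-(N,N-dimethylamide) of 3β,13-bis(TBS-oxy)gibberella-1,16-diene-7,19,20-trioic acid (C-20 on the α-face of C-10) | C=C1C[C@]23C[C@@]1(O[Si](C)(C)C(C)(C)C)CC[C@H]2[C@]1(C(=O)N(C)C)C=C[C@H](O[Si](C)(C)C(C)(C)C)[C@@](C)(C(=O)OC)[C@H]1[C@@H]3C(=O)OC | intermediate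
9 | 7,19-dimethyl ester 20-(N,N-dimethylamide) of 3β,13-bis(TBS-oxy)gibberell-16-ene-7,19,20-trioic acid | C=C1C[C@]23C[C@@]1(O[Si](C)(C)C(C)(C)C)CC[C@H]2[C@]1(C(=O)N(C)C)CC[C@H](O[Si](C)(C)C(C)(C)C)[C@@](C)(C(=O)OC)[C@H]1[C@@H]3C(=O)OC | intermediate
10 | 20-(N,N-dimethylamide) of 3β,13-bis(TBS-oxy)gibberell-16-ene-7,19,20-trioic acid (7,19-diacid) | C=C1C[C@]23C[C@@]1(O[Si](C)(C)C(C)(C)C)CC[C@H]2[C@]1(C(=O)N(C)C)CC[C@H](O[Si](C)(C)C(C)(C)C)[C@@](C)(C(=O)O)[C@H]1[C@@H]3C(=O)O | intermediate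
11 | GA28 19,20-anhydride (not isolated) | C=C1C[C@]23C[C@@]1(O)CC[C@H]2[C@]14CC[C@H](O)[C@@](C)(C(=O)OC4=O)[C@H]1[C@@H]3C(=O)O | intermediate
12 | GA28: 3β,13-dihydroxygibberell-16-ene-7,19,20-trioic acid | C=C1C[C@]23C[C@@]1(O)CC[C@H]2[C@]1(C(=O)O)CC[C@H](O)[C@@](C)(C(=O)O)[C@H]1[C@@H]3C(=O)O | target

## Step count and risks

Total step count: 7. Longest linear sequence: 7 (1 → 2 → 4 → 5 → 8 → 9 → 10 → 12).

**Step 4 (most likely to fail).** The [2,3] shift must build a quaternary centre 1,3-diaxial to the C-19 ester at 140 °C; relactonisation of O-2 onto C-19 and elimination to a diene are the competing paths. The fallback keeps the chirality transfer from O-2α but forms the bond by a [3,3] shift and excises the extra carbon; it sets out from 5 and comes back to the route at 12. Me3SiCHN2 (MeOH/toluene, 0 °C) gives the 2α-hydroxy dimethyl ester F1. EDC·HCl/DMAP with (4-methoxybenzyloxy)acetic acid gives the 2α-O-(PMB-oxy)acetate F2. Ireland–Claisen rearrangement (LiN(i-Pr)2, Me3SiCl, THF, −78 → 60 °C, aqueous work-up) gives the C-10α (PMB-oxy)acetic acid F3 with the alkene moved to the Δ1 position. DDQ (CH2Cl2/pH 7 buffer) frees the α-hydroxy acid F4. Pb(OAc)4 (benzene/MeOH, 0 °C) cleaves it to the Δ1 C-20 aldehyde F5. NaClO2/NaH2PO4/2-methyl-2-butene gives the Δ1 C-20 acid F6. Hydrogenation under the step 5 conditions (carboxyl-directed) gives the ring-A-saturated acid F7. Aqueous HF/MeCN gives the desilylated 7,19-dimethyl ester 20-acid F8, and n-PrSLi/HMPA (20 °C), then acid, gives 12.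

**Step 5.** The undirected 16-ene is a reactive 1,1-disubstituted alkene and iridium hydrides can also isomerise it, so selectivity rests on rate alone. The fallback reduces ring A by a mechanism that cannot touch an isolated alkene; it sets out from 8 and comes back at 9. Aqueous HF/MeCN gives the 3β,13-diol F9. MnO2 (CH2Cl2) oxidises only the allylic 3-OH to the 1-en-3-one F10. [(Ph3P)CuH]6 (benzene, 20 °C) conjugate reduction gives the saturated 3-ketone F11. KBH(s-Bu)3 (THF, −78 °C) attacks equatorially and returns the axial 3β-alcohol F12. TBSOTf/2,6-lutidine re-silylates both hydroxyls to give 9.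

**Step 7.** Cleavage of a neopentyl tertiary amide depends entirely on participation by the C-19 acid, and the acid medium must not rearrange the 13-hydroxy-16-ene unit. The fallback turns the amide into an ester before any acid is freed; it sets out from 9 and comes back at 12. MeOTf (2,6-di-tert-butylpyridine, CH2Cl2), then hydrolysis of the imidate salt at pH 4, gives the trimethyl ester F13 with loss of dimethylamine. NaSEt/DMF (80 °C) cleaves all three methyl esters to the bis-silyl triacid F14. Aqueous HF/MeCN gives 12.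

## Further compounds

F1 | step 4 | dimethyl 2α-hydroxy-3β,13-bis(TBS-oxy)-20-norgibberella-1(10),16-diene-7,19-dioate | C=C1C[C@]23C[C@@]1(O[Si](C)(C)C(C)(C)C)CC[C@H]2C1=C[C@@H](O)[C@H](O[Si](C)(C)C(C)(C)C)[C@@](C)(C(=O)OC)[C@H]1[C@@H]3C(=O)OC
F2 | step 4 | 2α-O-[(4-methoxybenzyloxy)acetyl] ester of F1 | C=C1C[C@]23C[C@@]1(O[Si](C)(C)C(C)(C)C)CC[C@H]2C1=C[C@@H](OC(=O)COCc4ccc(OC)cc4)[C@H](O[Si](C)(C)C(C)(C)C)[C@@](C)(C(=O)OC)[C@H]1[C@@H]3C(=O)OC
F3 | step 4 | C-10α (4-methoxybenzyloxy)(carboxy)methyl compound, 1,16-diene, 7,19-dimethyl ester, 3,13-bis-TBS ether (side-chain carbon unassigned) | C=C1C[C@]23C[C@@]1(O[Si](C)(C)C(C)(C)C)CC[C@H]2[C@]1(C(OCc4ccc(OC)cc4)C(=O)O)C=C[C@H](O[Si](C)(C)C(C)(C)C)[C@@](C)(C(=O)OC)[C@H]1[C@@H]3C(=O)OC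
F4 | step 4 | C-10α hydroxy(carboxy)methyl compound, 1,16-diene, 7,19-dimethyl ester, 3,13-bis-TBS ether | C=C1C[C@]23C[C@@]1(O[Si](C)(C)C(C)(C)C)CC[C@H]2[C@]1(C(O)C(=O)O)C=C[C@H](O[Si](C)(C)C(C)(C)C)[C@@](C)(C(=O)OC)[C@H]1[C@@H]3C(=O)OC
F5 | step 4 | dimethyl 20-oxo-3β,13-bis(TBS-oxy)gibberella-1,16-diene-7,19-dioate (C-20 aldehyde) | C=C1C[C@]23C[C@@]1(O[Si](C)(C)C(C)(C)C)CC[C@H]2[C@]1(C=O)C=C[C@H](O[Si](C)(C)C(C)(C)C)[C@@](C)(C(=O)OC)[C@H]1[C@@H]3C(=O)OC
F6 | step 4 | 7,19-dimethyl ester of 3β,13-bis(TBS-oxy)gibberella-1,16-diene-7,19,20-trioic acid (free C-20 acid) | C=C1C[C@]23C[C@@]1(O[Si](C)(C)C(C)(C)C)CC[C@H]2[C@]1(C(=O)O)C=C[C@H](O[Si](C)(C)C(C)(C)C)[C@@](C)(C(=O)OC)[C@H]1[C@@H]3C(=O)OC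
F7 | step 4 | 7,19-dimethyl ester of 3β,13-bis(TBS-oxy)gibberell-16-ene-7,19,20-trioic acid (free C-20 acid) | C=C1C[C@]23C[C@@]1(O[Si](C)(C)C(C)(C)C)CC[C@H]2[C@]1(C(=O)O)CC[C@H](O[Si](C)(C)C(C)(C)C)[C@@](C)(C(=O)OC)[C@H]1[C@@H]3C(=O)OC
F8 | step 4 | 7,19-dimethyl ester of 3β,13-dihydroxygibberell-16-ene-7,19,20-trioic acid (free C-20 acid) | C=C1C[C@]23C[C@@]1(O)CC[C@H]2[C@]1(C(=O)O)CC[C@H](O)[C@@](C)(C(=O)OC)[C@H]1[C@@H]3C(=O)OC
F9 | step 5 | 7,19-dimethyl ester 20-(N,N-dimethylamide) of 3β,13-dihydroxygibberella-1,16-diene-7,19,20-trioic acid | C=C1C[C@]23C[C@@]1(O)CC[C@H]2[C@]1(C(=O)N(C)C)C=C[C@H](O)[C@@](C)(C(=O)OC)[C@H]1[C@@H]3C(=O)OC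
F10 | step 5 | 7,19-dimethyl ester 20-(N,N-dimethylamide) of 13-hydroxy-3-oxogibberella-1,16-diene-7,19,20-trioic acid (1-en-3-one) | C=C1C[C@]23C[C@@]1(O)CC[C@H]2[C@]1(C(=O)N(C)C)C=CC(=O)[C@@](C)(C(=O)OC)[C@H]1[C@@H]3C(=O)OC
F11 | step 5 | 7,19-dimethyl ester 20-(N,N-dimethylamide) of 13-hydroxy-3-oxogibberell-16-ene-7,19,20-trioic acid | C=C1C[C@]23C[C@@]1(O)CC[C@H]2[C@]1(C(=O)N(C)C)CCC(=O)[C@@](C)(C(=O)OC)[C@H]1[C@@H]3C(=O)OC
F12 | step 5 | 7,19-dimethyl ester 20-(N,N-dimethylamide) of 3β,13-dihydroxygibberell-16-ene-7,19,20-trioic acid | C=C1C[C@]23C[C@@]1(O)CC[C@H]2[C@]1(C(=O)N(C)C)CC[C@H](O)[C@@](C)(C(=O)OC)[C@H]1[C@@H]3C(=O)OC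
F13 | step 7 | trimethyl 3β,13-bis(TBS-oxy)gibberell-16-ene-7,19,20-trioate | C=C1C[C@]23C[C@@]1(O[Si](C)(C)C(C)(C)C)CC[C@H]2[C@]1(C(=O)OC)CC[C@H](O[Si](C)(C)C(C)(C)C)[C@@](C)(C(=O)OC)[C@H]1[C@@H]3C(=O)OC
F14 | step 7 | 3β,13-bis(TBS-oxy)gibberell-16-ene-7,19,20-trioic acid | C=C1C[C@]23C[C@@]1(O[Si](C)(C)C(C)(C)C)CC[C@H]2[C@]1(C(=O)O)CC[C@H](O[Si](C)(C)C(C)(C)C)[C@@](C)(C(=O)O)[C@H]1[C@@H]3C(=O)O
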